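The side chain (C1′ at the ring to C19′) is cut between vinylic C11′ and allylic C12′ of its cis C10′=C11′ alkene, an isolated double bond remote from ring and carbinol. A Zweifel olefination makes this bond and the Z geometry in one operation: n-octyllithium adds to an (E)-alkenyl pinacol boronate, iodine triggers a 1,2-shift of octyl from boron to carbon, and anti elimination turns E into Z. The precursor is an (E)-alkenylboronate tethered to a dioxolane-masked 3-methoxybenzyl ketone, the anisole being the latent cyclohexenone ring. Birch reduction, copper-catalysed asymmetric conjugate boration–oxidation (tertiary alcohol), Saegusa desaturation and deprotection then complete the target.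

Key step: step 5

Assumption: the (R,R) antipode of QuinoxP* is taken to deliver the boryl group to the face of C3 that gives 16 and 17 as drawn; if a test run shows the opposite sense, the (S,S) ligand is used without other change.

Step 1
Reactants: 1 dec-9-ynoic acid
Product: 2 N-methoxy-N-methyldec-9-ynamide
Conditions: 1,1′-carbonyldiimidazole (1.1 equiv), CH2Cl2, rt; then MeNH(OMe)·HCl (1.2 equiv), rt
Reagents that add atoms: N,O-dimethylhydroxylamine hydrochloride, CNOC.Cl
Why: Weinreb amide formation through the acyl imidazolide is a routine amidation that leaves the terminal alkyne untouched.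

Step 2
Reactants: 2 N-methoxy-N-methyldec-9-ynamide; 3 (3-methoxybenzyl)magnesium chloride
Product: 4 1-(3-methoxyphenyl)undec-10-yn-2-one
Conditions: 3 (2.2 equiv, THF solution), THF, 0 °C; aq. NH4Cl
Reagents that add atoms: none
Why: Weinreb ketone synthesis: the chelated tetrahedral magnesium adduct resists a second addition until work-up, and the excess of Grignard reagent covers any deprotonation of the alkyne C–H.

Step 3
Reactants: 4 1-(3-methoxyphenyl)undec-10-yn-2-one
Product: 5 2-(3-methoxybenzyl)-2-(non-8-yn-1-yl)-1,3-dioxolane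
Conditions: HOCH2CH2OH (5 equiv), p-TsOH·H2O (cat.), benzene, reflux, Dean–Stark trap
Reagents that add atoms: ethylene glycol, OCCO
Why: Acid-catalysed ketalisation with azeotropic removal of water masks the ketone as a dioxolane that should survive the organolithium, dissolving-metal, basic and enolisation conditions that follow.

Step 4
Reactants: 5 2-(3-methoxybenzyl)-2-(non-8-yn-1-yl)-1,3-dioxolane
Product: 6 2-[(1E)-9-[2-(3-methoxybenzyl)-1,3-dioxolan-2-yl]non-1-en-1-yl]-4,4,5,5-tetramethyl-1,3,2-dioxaborolane
Conditions: HBpin (1.3 equiv), Cp2Zr(H)Cl (10 mol%), Et3N (10 mol%), neat, 60 °C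
Reagents that add atoms: pinacolborane, CC1(C)OBOC1(C)C
Why: Zirconocene hydride-catalysed syn hydroboration of a terminal alkyne places boron on the terminal carbon and should give only the (E)-alkenylboronate.

Step 5
Reactants: 6 (E)-alkenyl pinacol boronate; 7 1-iodooctane
Product: 11 2-[(8Z)-heptadec-8-en-1-yl]-2-(3-methoxybenzyl)-1,3-dioxolane, via n-octyllithium 8 (not isolated), via lithium alkenyl(octyl)boronate 9 (not isolated), via β-iodoboronic ester 10 (not isolated)
Conditions: 7 (1.3 equiv), t-BuLi (2.6 equiv), Et2O/pentane, −78 °C, then rt, 1 h; 6, THF, −78 °C; I2 (1.3 equiv) in THF, −78 °C; NaOMe (3 equiv) in MeOH, −78 °C → rt; aq. Na2S2O3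
Reagents that add atoms: none
Why: Lithium–iodine exchange gives n-octyllithium 8, which adds to the boron atom of 6 to form the tetracoordinate boronate 9; iodine then activates the alkene as an iodonium ion and triggers a 1,2-metallate shift of the octyl group from boron to the adjacent alkenyl carbon, anti to the new carbon–iodine bond, which creates the C11′–C12′ bond and the β-iodoboronic ester 10. Methoxide attacks boron and induces anti elimination of boron and iodide, so that the E geometry of 6 is translated stereospecifically into the Z alkene of 11. This is the Zweifel olefination in its boronic ester/organolithium form. No ring is closed and no stereogenic carbon remains in the product; the only stereo-element set is the C10′=C11′ geometry, controlled by the E configuration of the alkenylboronate and the anti course of both migration and elimination. The step needs migration of the octyl group alone, which is secured because the pinacol oxygens do not migrate and residual t-BuLi is destroyed by the ether solvent on warming before 6 is added; the dioxolane and the anisole ring are inert to the organolithium at −78 °C.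

Step 6
Reactants: 11 2-[(8Z)-heptadec-8-en-1-yl]-2-(3-methoxybenzyl)-1,3-dioxolane
Product: 14 3-{[2-((8Z)-heptadec-8-en-1-yl)-1,3-dioxolan-2-yl]methyl}cyclohex-2-en-1-one, via dihydroanisole 12 (not isolated), via β,γ-unsaturated ketone 13 (not isolated)
Conditions: Li (excess), NH3(l)/THF, t-BuOH, −78 → −33 °C; solid NH4Cl, evaporation of NH3; (CO2H)2, THF/MeOH/H2O, rt; then DBU (0.2 equiv), CH2Cl2, rt
Reagents that add atoms: water, O
Why: Birch reduction of a 3-alkylanisole leaves both donor substituents on sp2 carbons (1-methoxy-5-alkylcyclohexa-1,4-diene) and does not touch the isolated Z alkene or the dioxolane; oxalic acid hydrolyses only the enol ether, and base moves the β,γ double bond into conjugation.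

Step 7
Reactants: 14 3-{[2-((8Z)-heptadec-8-en-1-yl)-1,3-dioxolan-2-yl]methyl}cyclohex-2-en-1-one
Product: 17 (3S)-3-{[2-((8Z)-heptadec-8-en-1-yl)-1,3-dioxolan-2-yl]methyl}-3-hydroxycyclohexan-1-one, via boron enolate 15 (not isolated), via β-boryl ketone 16 (not isolated)
Conditions: B2pin2 (1.5 equiv), [Cu(MeCN)4]PF6 (10 mol%), (R,R)-QuinoxP* (12 mol%), LiOt-Bu (15 mol%), DMSO/THF, rt; then NaBO3·4H2O, THF/H2O, rt
Reagents that add atoms: bis(pinacolato)diboron, CC1(C)OB(OC1(C)C)B1OC(C)(C)C(C)(C)O1 (boryl groups of 15 and 16 only); sodium perborate NaBO3·4H2O, [Na+].[Na+].O[B-]1(O)OO[B-](O)(O)OO1 (hydroxyl oxygen of 17)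
Why: Copper-catalysed asymmetric conjugate boration of a β-substituted cyclic enone: the bisphosphine-bound monovalent copper boryl adds to one enantiotopic face of C3 (ligand control) to set the boron-bearing quaternary centre, the copper enolate is trapped by B2pin2 as boron enolate 15, and perborate oxidation of the carbon–boron bond with retention gives the tertiary alcohol.

Step 8
Reactants: 17 (3S)-3-{[2-((8Z)-heptadec-8-en-1-yl)-1,3-dioxolan-2-yl]methyl}-3-hydroxycyclohexan-1-one
Product: 19 (5S)-5-{[2-((8Z)-heptadec-8-en-1-yl)-1,3-dioxolan-2-yl]methyl}-5-[(trimethylsilyl)oxy]cyclohex-2-en-1-one, via bis(trimethylsilyl) derivative 18 (not isolated)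
Conditions: Me3SiCl (5 equiv) and LiN(i-Pr)2 (LDA, commercial solution, 2.4 equiv) premixed in THF, −78 °C, then 17, −78 → 0 °C; removal of volatiles; Pd(OAc)2 (1.1 equiv), MeCN, rt
Reagents that add atoms: chlorotrimethylsilane, C[Si](C)(C)Cl
Why: Internal-quench kinetic enolisation removes a proton from the less hindered C6 methylene rather than from C2 next to the quaternary carbinol, whose alkoxide is silylated in the same pot before retro-aldol ring opening can erode the stereocentre, and Saegusa–Ito oxidation (β-hydride elimination from the divalent palladium enolate) of the resulting silyl enol ether gives the enone, C3 having no hydrogen so that only the C5–C6 double bond can form.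

Step 9
Reactants: 19 (5S)-5-{[2-((8Z)-heptadec-8-en-1-yl)-1,3-dioxolan-2-yl]methyl}-5-[(trimethylsilyl)oxy]cyclohex-2-en-1-one
Product: 21 (5R)-5-hydroxy-5-[(10Z)-2-oxononadec-10-en-1-yl]cyclohex-2-en-1-one, via hydroxy ketal 20 (not isolated)
Conditions: pyridinium p-toluenesulfonate (0.3 equiv), acetone/H2O (10:1), 45 °C
Reagents that add atoms: water, O
Why: Weakly acidic hydrolysis/transketalisation first cleaves the labile tertiary trimethylsilyl ether and then the dioxolane, the mild acid being chosen so that the tertiary β-hydroxy ketone is not dehydrated towards the phenol; the descriptor changes from S to R only because the priorities of the substituents change.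

Compound list
1 | dec-9-ynoic acid | C#CCCCCCCCC(=O)O | starting material
2 | N-methoxy-N-methyldec-9-ynamide | C#CCCCCCCCC(=O)N(C)OC | intermediate
3 | (3-methoxybenzyl)magnesium chloride | COc1cccc(C[Mg]Cl)c1 | starting material
4 | 1-(3-methoxyphenyl)undec-10-yn-2-one | COc1cccc(CC(=O)CCCCCCCC#C)c1 | intermediate
5 | 2-(3-methoxybenzyl)-2-(non-8-yn-1-yl)-1,3-dioxolane | COc1cccc(CC2(CCCCCCCC#C)OCCO2)c1 | intermediate
6 | 2-[(1E)-9-[2-(3-methoxybenzyl)-1,3-dioxolan-2-yl]non-1-en-1-yl]-4,4,5,5-tetramethyl-1,3,2-dioxaborolane | COc1cccc(CC2(CCCCCCC/C=C/B3OC(C)(C)C(C)(C)O3)OCCO2)c1 | intermediate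
7 | 1-iodooctane | CCCCCCCCI | starting material
8 | n-octyllithium | [Li]CCCCCCCC | intermediate
9 | lithium boronate from 6 and 8 (octyl and (E)-alkenyl groups on tetracoordinate boron) | [Li+].CCCCCCCC[B-]1(/C=C/CCCCCCCC2(Cc3cccc(OC)c3)OCCO2)OC(C)(C)C(C)(C)O1 | intermediate
10 | racemic (8R*,9R*)-2-[8-iodo-9-(4,4,5,5-tetramethyl-1,3,2-dioxaborolan-2-yl)heptadecyl]-2-(3-methoxybenzyl)-1,3-dioxolane (anti adduct, one enantiomer drawn) | CCCCCCCC[C@@H](B1OC(C)(C)C(C)(C)O1)[C@H](I)CCCCCCCC2(Cc3cccc(OC)c3)OCCO2 | intermediate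
11 | 2-[(8Z)-heptadec-8-en-1-yl]-2-(3-methoxybenzyl)-1,3-dioxolane | CCCCCCCC/C=C\CCCCCCCC1(Cc2cccc(OC)c2)OCCO1 | intermediate
12 | 2-[(8Z)-heptadec-8-en-1-yl]-2-[(5-methoxycyclohexa-1,4-dien-1-yl)methyl]-1,3-dioxolane | CCCCCCCC/C=C\CCCCCCCC1(CC2=CCC=C(OC)C2)OCCO1 | intermediate
13 | 3-{[2-((8Z)-heptadec-8-en-1-yl)-1,3-dioxolan-2-yl]methyl}cyclohex-3-en-1-one | CCCCCCCC/C=C\CCCCCCCC1(CC2=CCCC(=O)C2)OCCO1 | intermediate
14 | 3-{[2-((8Z)-heptadec-8-en-1-yl)-1,3-dioxolan-2-yl]methyl}cyclohex-2-en-1-one | CCCCCCCC/C=C\CCCCCCCC1(CC2=CC(=O)CCC2)OCCO1 | intermediate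
15 | 2-{[(3S)-3-{[2-((8Z)-heptadec-8-en-1-yl)-1,3-dioxolan-2-yl]methyl}-3-(4,4,5,5-tetramethyl-1,3,2-dioxaborolan-2-yl)cyclohex-1-en-1-yl]oxy}-4,4,5,5-tetramethyl-1,3,2-dioxaborolane (boron enolate) | CCCCCCCC/C=C\CCCCCCCC2(C[C@]1(B3OC(C)(C)C(C)(C)O3)CCCC(OB3OC(C)(C)C(C)(C)O3)=C1)OCCO2 | intermediate
16 | (3R)-3-{[2-((8Z)-heptadec-8-en-1-yl)-1,3-dioxolan-2-yl]methyl}-3-(4,4,5,5-tetramethyl-1,3,2-dioxaborolan-2-yl)cyclohexan-1-one | CCCCCCCC/C=C\CCCCCCCC2(C[C@]1(B3OC(C)(C)C(C)(C)O3)CCCC(=O)C1)OCCO2 | intermediate
17 | (3S)-3-{[2-((8Z)-heptadec-8-en-1-yl)-1,3-dioxolan-2-yl]methyl}-3-hydroxycyclohexan-1-one | CCCCCCCC/C=C\CCCCCCCC2(C[C@]1(O)CCCC(=O)C1)OCCO2 | intermediate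
18 | trimethylsilyl enol ether (C1=C6) of the O-trimethylsilyl ether of 17, (S) at the silyloxy-bearing quaternary carbon | CCCCCCCC/C=C\CCCCCCCC2(C[C@]1(O[Si](C)(C)C)CCC=C(O[Si](C)(C)C)C1)OCCO2 | intermediate
19 | (5S)-5-{[2-((8Z)-heptadec-8-en-1-yl)-1,3-dioxolan-2-yl]methyl}-5-[(trimethylsilyl)oxy]cyclohex-2-en-1-one | CCCCCCCC/C=C\CCCCCCCC2(C[C@]1(O[Si](C)(C)C)CC=CC(=O)C1)OCCO2 | intermediate
20 | (5S)-5-{[2-((8Z)-heptadec-8-en-1-yl)-1,3-dioxolan-2-yl]methyl}-5-hydroxycyclohex-2-en-1-one | CCCCCCCC/C=C\CCCCCCCC2(C[C@]1(O)CC=CC(=O)C1)OCCO2 | intermediate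
21 | (5R)-5-hydroxy-5-[(10Z)-2-oxononadec-10-en-1-yl]cyclohex-2-en-1-one | CCCCCCCC/C=C\CCCCCCCC(=O)C[C@]1(O)CC=CC(=O)C1 | target

Total step count: 9. Longest linear sequence: 9 steps (1 → 21); 3 and 7 are purchased and enter directly.

Steps most likely to fail

1. Step 7. The boryl transfer to the β-carbon may be sluggish or poorly face-selective, because the dioxolane makes the β-substituent neopentyl-like, and the sense of induction is assumed. The fallback sets out from 14 and forms the carbon–oxygen bond by nucleophilic epoxidation instead. Iminium-type asymmetric epoxidation with the trifluoroacetate salt of 9-amino-9-deoxy-epi-quinine (or of its quinidine-derived pseudo-enantiomer, whichever gives the drawn epoxide) and aqueous H2O2 in dioxane should give the epoxy ketone (1S,6R)-6-{[2-((8Z)-heptadec-8-en-1-yl)-1,3-dioxolan-2-yl]methyl}-7-oxabicyclo[4.1.0]heptan-2-one F1. Reductive cleavage of its α carbon–oxygen bond with phenylselenide (PhSeSePh, NaBH4, EtOH, AcOH) leaves the tertiary carbon–oxygen bond intact and comes back to the route at 17.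

2. Step 8. Enolisation may occur at C2 instead of C6, or stoichiometric divalent palladium may isomerise or oxidise the Z alkene. The fallback sets out from 17 and avoids both the enol silane and palladium. Direct α,β-dehydrogenation with 2-iodoxybenzoic acid and 4-methoxypyridine N-oxide in DMSO at rt can only introduce the C5–C6 double bond, because C3 carries no hydrogen. It gives the free hydroxy enone and comes back to the route at 20, which is then deketalised under the conditions of step 9.

3. Step 9. Acid-promoted loss of the tertiary hydroxyl (β-elimination followed by tautomerisation to a phenol) may compete with slow hydrolysis of the hindered dioxolane. The fallback sets out from 11, where acid is harmless, and carries the side-chain carbonyl as a secondary alcohol so that the last step is a neutral oxidation.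
   - Aqueous HCl in THF should give (10Z)-1-(3-methoxyphenyl)nonadec-10-en-2-one F2.
   - NaBH4 in MeOH should give racemic (10Z)-1-(3-methoxyphenyl)nonadec-10-en-2-ol F3.
   - Birch reduction, hydrolysis and isomerisation under the conditions of step 6 should give 3-[(10Z)-2-hydroxynonadec-10-en-1-yl]cyclohex-2-en-1-one F4.
   - Boration–oxidation under the conditions of step 7 should give (3R)-3-hydroxy-3-[(10Z)-2-hydroxynonadec-10-en-1-yl]cyclohexan-1-one F5 as both epimers at the side-chain carbinol.
   - Silylation of both hydroxyls, enol silane formation and Pd(OAc)2 oxidation under the conditions of step 8, followed by citric acid in MeOH, should give (5R)-5-hydroxy-5-[(10Z)-2-hydroxynonadec-10-en-1-yl]cyclohex-2-en-1-one F6.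
   - Dess–Martin oxidation of the secondary alcohol (NaHCO3, CH2Cl2) removes the extra stereocentre and comes back to the route at 21.

Further compounds
F1 | step 7 | (1S,6R)-6-{[2-((8Z)-heptadec-8-en-1-yl)-1,3-dioxolan-2-yl]methyl}-7-oxabicyclo[4.1.0]heptan-2-one | CCCCCCCC/C=C\CCCCCCCC3(C[C@]1(O2)CCCC(=O)[C@H]12)OCCO3
F0 | step 8 | none | none
F2 | step 9 | (10Z)-1-(3-methoxyphenyl)nonadec-10-en-2-one | CCCCCCCC/C=C\CCCCCCCC(=O)Cc1cccc(OC)c1
F3 | step 9 | racemic (10Z)-1-(3-methoxyphenyl)nonadec-10-en-2-ol | CCCCCCCC/C=C\CCCCCCCC(O)Cc1cccc(OC)c1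
F4 | step 9 | racemic 3-[(10Z)-2-hydroxynonadec-10-en-1-yl]cyclohex-2-en-1-one | CCCCCCCC/C=C\CCCCCCCC(O)CC1=CC(=O)CCC1
F5 | step 9 | (3R)-3-hydroxy-3-[(10Z)-2-hydroxynonadec-10-en-1-yl]cyclohexan-1-one, both epimers at the side-chain carbinol | CCCCCCCC/C=C\CCCCCCCC(O)C[C@]1(O)CCCC(=O)C1
F6 | step 9 | (5R)-5-hydroxy-5-[(10Z)-2-hydroxynonadec-10-en-1-yl]cyclohex-2-en-1-one, both epimers at the side-chain carbinol | CCCCCCCC/C=C\CCCCCCCC(O)C[C@]1(O)CC=CC(=O)C1
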